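A small charge of incoming ligand can be judged by a count before any rate. Each complex stands in one of three forms, and bound ligand is [complex with one exchanged] + 2[complex with two exchanged], so [complex with two exchanged] − [starting complex] equals bound ligand minus the charged complex. For the complex with two exchanged to pass the starting complex, a share of 1.00 of the ligand must be bound in theta: this is the needed share, charged starting complex over charged incoming ligand. In theta, the incoming ligand is the limiting reagent, and reaching that share would leave none of it free or dormant.

the same everywhere: starting complex 10 mM
- blue: incoming ligand 7.9 mM (fed, over 10 h); leaving ligand 20 mM; run made earlier
- red: incoming ligand 25 mM (fed, over 10 h); leaving ligand 20 mM; run made earlier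
- theta: incoming ligand 10.0 mM (fed, over 10 h); leaving ligand 20.0 mM; time 12 h
- epsilon: incoming ligand 30.0 mM (fed, over 10 h); leaving ligand 20.0 mM; time 12 h
- beta: incoming ligand 15.0 mM (fed, over 10 h); leaving ligand 20.0 mM; time 12 h

| run | time / h | complex with two exchanged / % | complex with one exchanged / % | starting complex / % |
|---|---|---|---|---|
| blue | 2.00 | 0 | 3 | 100 |
| blue | 4.00 | 1 | 11 | 91 |
| blue | 6.00 | 5 | 16 | 81 |
| blue | 8.00 | 11 | 19 | 72 |
| red | 0.667 | 0 | 1 | 99 |
| red | 1.50 | 0 | 4 | 97 |
| red | 4.00 | 9 | 22 | 70 |
| red | 8.00 | 41 | 24 | 33 |

(standard deviation of a reading: 2 percentage points)

- the analysis behind the earlier runs scatters by 2 percentage points, standard deviation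
- candidate steps: starting complex + incoming ligand <-> leaving ligand + complex with one exchanged; incoming ligand <-> dormant form; complex with one exchanged + incoming ligand <-> leaving ligand + complex with two exchanged

* which of these holds the largest part of the starting complex at the end of theta (complex with two exchanged / complex with one exchanged / starting complex)
* which of these holds the largest part of the starting complex at the end of epsilon (complex with two exchanged / complex with one exchanged / starting complex)
* which of these holds the largest part of the starting complex at the end of beta (complex with two exchanged / complex with one exchanged / starting complex)
* how much complex with two exchanged is there at the end of theta, in percent of the starting complex charged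

My own reckoning takes the bound share of what had been fed. At 8.00 h it reads 0.649 in blue and 0.530 in red, and red's share climbed by 0.130 between 4.00 h and 8.00 h. Adding that climb to blue's share, for a span of the same length up to 12 h, gives theta about 0.779, so its starting complex should stand above its complex with two exchanged by 22.1 % of the complex charged, and with the 24 % of complex with one exchanged read in red at 8.00 h, its complex with two exchanged comes to 27.0 %. Epsilon needs 0.333, less than red's reading, so the complex with two exchanged should pass the starting complex there. Beta needs 0.667, more than blue's reading, and the mean of the two readings plus the climb gives 0.720, so the same complex should pass the starting complex in beta by a narrow margin. With the complex with one exchanged near that reading of 24 %, the larger of the other two should hold 38.0 % or more, so one of those two should lead in each flask.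

The forecast named starting complex for theta, complex with two exchanged for epsilon and complex with two exchanged for beta, with 27 % for the amount asked, saying of theta “so starting complex remains largest”.

Theta ends with 23.4 % of complex with two exchanged, and 22 % of its incoming ligand is still free at 12.0 h. Its bound share is 0.746 against the needed 1.00, and its starting complex holds 48.8 %, the largest part. Beta ends with 40.5 % of complex with two exchanged against 33.1 % of starting complex, and epsilon with 79.6 % against 7.81 %.

    starting complex + incoming ligand ⇌ leaving ligand + complex with one exchanged (K = 17.0, k = 30.0 M⁻¹ h⁻¹)
    incoming ligand ⇌ dormant form (K = 0.540, k = 0.0120 h⁻¹)
    complex with one exchanged + incoming ligand ⇌ leaving ligand + complex with two exchanged (K = 44.0, k = 44.0 M⁻¹ h⁻¹)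

A further flask like theta, with 17 mM of incoming ligand, has a needed share of 0.588, below theta's bound 0.746, so the complex with two exchanged should pass the starting complex there. It ends with 47.0 % of that complex against 28 % of starting complex, at a bound share of 0.700.

The data are calculated for substances that don't exist, noise included.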